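**Plan**

- Retrosynthesis: the C6–Br bond is traced back to a carboxyl group (ipso-bromodecarboxylation) and the C3–Br and C4–Br bonds to C–H. The resulting 2,3-dihydroxy-6-methylbenzoic acid, carried as its methyl ester and 3-O-methyl ether, is then cut at the ring bonds C2–C3 and C5–C6.
- Enabling feature, with the ring numbered C1(OH), C2(OH), C3(Br), C4(Br), C5(CH3), C6(Br): C6–C1–C2 with its two adjacent oxygens is the C2–C3–C4 segment of methyl 4-methoxyacetoacetate, whose ester on C6 stands in for bromine. C3–C4–C5 with the methyl group is the three-carbon backbone of 4,4-dimethoxybutan-2-one.
- Forward order: the keto ester is silylated twice to the bis-silyl dienol ether. A TiCl4 [3+3] cyclocondensation with the keto acetal then forms the only ring directly at the aromatic oxidation level. Saponification, O-demethylation and tribromination with loss of CO2 follow.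
- Stereochemistry: the target has no stereocentre and no stereogenic double bond, so nothing has to be set.

Key step: step 3

Remark on the chemistry: the enol ether double bonds of 2, 3, 4 and 6 are drawn as single isomers for definiteness. Isomer mixtures are expected to behave alike, because these double bonds end in the benzene ring. The sp3 centres of 6 and 7 form without control and are written without descriptors, since aromatization removes them.

**Route**

Step 1
Reactants: 1 methyl 4-methoxy-3-oxobutanoate
Product: 2 methyl (Z)-4-methoxy-3-(trimethylsilyloxy)but-2-enoate
Conditions: Me3SiCl (1.5 equiv), Et3N (1.6 equiv), toluene, 20 °C, 48 h; filtration under argon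
Reagents that add atoms: chlorotrimethylsilane, C[Si](C)(C)Cl
Why: Soft enolization of the beta-keto ester by the amine and O-silylation by the chlorosilane (silyl enol ether formation) should give the conjugated 3-silyloxy enoate, the usual first stage of a 1,3-bis(silyl enol ether) synthesis.

Step 2
Reactants: 2 methyl (Z)-4-methoxy-3-(trimethylsilyloxy)but-2-enoate
Product: 4 (1Z,3Z)-1,4-dimethoxy-1,3-bis(trimethylsilyloxy)buta-1,3-diene, via lithium dienolate 3 (not isolated)
Conditions: LiN(iPr)2 (1.3 equiv), THF, −78 °C, 1 h; Me3SiCl (1.4 equiv), −78 → 20 °C; pentane, filtration under argon, used crude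
Reagents that add atoms: chlorotrimethylsilane, C[Si](C)(C)Cl
Why: The amide base should remove a gamma proton (C4) of the vinylogous ester to give the extended lithium dienolate 3, which the oxophilic chlorosilane traps on oxygen (O-silylation of an ester dienolate) to give the electron-rich diene.

Step 3
Reactants: 4 (1Z,3Z)-1,4-dimethoxy-1,3-bis(trimethylsilyloxy)buta-1,3-diene and 5 4,4-dimethoxybutan-2-one
Product: 8 methyl 2-hydroxy-3-methoxy-6-methylbenzoate, via open-chain silyl ketene acetal 6 (not isolated), via cyclic aldol 7 (not isolated)
Conditions: TiCl4 (1.1 equiv), CH2Cl2, −78 → 20 °C, 14 h; then ice/H2O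
Reagents that add atoms: none
Why: TiCl4 should ionize the dimethyl acetal of 5 to an oxocarbenium ion, which the methoxy-bearing terminal carbon of 4 attacks in a vinylogous Mukaiyama aldol reaction, forming the bond between the future C2 and C3 of the target (6). The remaining ketene silyl acetal carbon then adds to the titanium-activated methyl ketone in an intramolecular Mukaiyama aldol addition, a 6-(enolexo)-exo-trig closure that forms the C5–C6 bond and the only ring (7). The acetal-derived methoxy group of 7 lies beta to the ring ketone and is lost by beta-elimination, whereas the diene-derived methoxy group is alpha and stays; dehydration of the tertiary carbinol and enolization then give the arene without an oxidant. The closest known reaction type is the TiCl4-mediated formal [3+3] cyclocondensation of 1,3-bis(silyl enol ethers) with beta-keto acetals to give salicylates. No stereocentre survives, since all sp3 centres of 6 and 7 are erased on aromatization. The selectivity needed is regiochemical: the most nucleophilic site (the diene terminus) must pair with the most electrophilic one (the ionized acetal, far more reactive than the ketone at −78 °C), which places the methyl group next to the ester-bearing carbon.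

Step 4
Reactants: 8 methyl 2-hydroxy-3-methoxy-6-methylbenzoate
Product: 9 2-hydroxy-3-methoxy-6-methylbenzoic acid
Conditions: KOH (5 equiv), MeOH/H2O (1:1), reflux, N2; then aq. HCl, 0 °C, to pH 1
Reagents that add atoms: potassium hydroxide, [K+].[OH-]
Why: Saponification of the methyl ester by acyl substitution should free the acid while the aryl methyl ether and the phenoxide are inert to hot alkali; it is placed before demethylation because a catecholate would be air-sensitive in base.

Step 5
Reactants: 9 2-hydroxy-3-methoxy-6-methylbenzoic acid
Product: 10 2,3-dihydroxy-6-methylbenzoic acid
Conditions: BBr3 (3.5 equiv), CH2Cl2, −78 → 20 °C; then H2O, 0 °C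
Reagents that add atoms: none
Why: Lewis-acid aryl methyl ether cleavage should occur by bromide attack on the O-methyl group of the boron–ether complex, while the acid and phenol only form borate esters that hydrolyse on work-up.

Step 6
Reactants: 10 2,3-dihydroxy-6-methylbenzoic acid
Product: 12 3,4,6-tribromo-5-methylbenzene-1,2-diol, via dibromo acid 11 (not isolated)
Conditions: Br2 (2.0 equiv), AcOH, 20 °C, dark; then H2O (to about 75% aq. AcOH), Br2 (1.1 equiv), 20 → 40 °C; then aq. NaHSO3
Reagents that add atoms: bromine, BrBr
Why: Electrophilic aromatic bromination should first take the two free ring positions (each ortho or para to one hydroxyl) to give 11, after which bromine attacks the carboxyl-bearing carbon ortho to a hydroxyl and the resulting cyclohexadienone loses CO2 (ipso-bromodecarboxylation of an ortho-hydroxybenzoic acid, as in the conversion of salicylic acid to tribromophenol).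

**Compound list**

1 | methyl 4-methoxy-3-oxobutanoate (methyl 4-methoxyacetoacetate) | COCC(=O)CC(=O)OC | starting material
2 | methyl (Z)-4-methoxy-3-(trimethylsilyloxy)but-2-enoate | COC/C(O[Si](C)(C)C)=C/C(=O)OC | intermediate
3 | lithium (1E,3Z)-1,4-dimethoxy-3-(trimethylsilyloxy)buta-1,3-dien-1-olate (formed in the flask) | CO/C([O-])=C/C(O[Si](C)(C)C)=C/OC.[Li+] | intermediate
4 | (1Z,3Z)-1,4-dimethoxy-1,3-bis(trimethylsilyloxy)buta-1,3-diene | CO/C(O[Si](C)(C)C)=C/C(O[Si](C)(C)C)=C/OC | intermediate
5 | 4,4-dimethoxybutan-2-one | CC(=O)CC(OC)OC | starting material
6 | (Z)-1,4,5-trimethoxy-1-(trimethylsilyloxy)oct-1-ene-3,7-dione (formed in the flask; diastereomer mixture) | CO/C(O[Si](C)(C)C)=C/C(=O)C(OC)C(OC)CC(C)=O | intermediate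
7 | methyl 2-hydroxy-4,5-dimethoxy-2-methyl-6-oxocyclohexane-1-carboxylate (formed in the flask, titanium-bound; diastereomer mixture) | COC(=O)C1C(=O)C(OC)C(OC)CC1(C)O | intermediate
8 | methyl 2-hydroxy-3-methoxy-6-methylbenzoate | COC(=O)c1c(C)ccc(OC)c1O | intermediate
9 | 2-hydroxy-3-methoxy-6-methylbenzoic acid | COc1ccc(C)c(C(=O)O)c1O | intermediate
10 | 2,3-dihydroxy-6-methylbenzoic acid | Cc1ccc(O)c(O)c1C(=O)O | intermediate
11 | 4,5-dibromo-2,3-dihydroxy-6-methylbenzoic acid (formed in the flask) | Cc1c(Br)c(Br)c(O)c(O)c1C(=O)O | intermediate
12 | 3,4,6-tribromo-5-methylbenzene-1,2-diol | Cc1c(Br)c(O)c(O)c(Br)c1Br | target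

**Step count**

Total: 6 steps. Longest linear sequence: 6 steps (1 → 12); 5 is bought and enters at step 3.

**Steps most likely to fail**

1. Step 3. The diene terminus may attack the ketone instead of the ionized acetal, the diene may be protodesilylated by adventitious HCl before it reacts, or the sequence may stall before aromatization. The fallback sets out from 4 and 5 and comes back at 8, with the two bond formations separated. Compounds 4 and 5 are combined with catalytic Me3SiOTf in CH2Cl2 at −78 °C. This acetal Mukaiyama aldol reaction should stop after the first C–C bond because the ketone is not activated. Work-up with aqueous NaHCO3 should give methyl 4,5-dimethoxy-3,7-dioxooctanoate F1 as a diastereomer mixture. F1 is then closed under Knoevenagel conditions (piperidinium acetate, toluene, reflux with removal of water), the beta-keto ester methylene condensing with the methyl ketone. Elimination of methanol and enolization should deliver 8.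

2. Step 6. Ipso attack at the crowded carboxyl-bearing carbon may be slow, so that the reaction stops at 11 while the excess bromine oxidizes the catechol to an ortho-quinone. The fallback sets out from 10 and comes back at 12, with carboxyl removal separated from halogenation. Compound 10 is heated in quinoline at about 190 °C under argon, with catalytic Cu2O if needed. This protodecarboxylation of an ortho-hydroxybenzoic acid should give 4-methylbenzene-1,2-diol F2. F2 is then treated with Br2 (3 equiv) in AcOH at 20 °C, which should brominate the three free positions, each ortho or para to a hydroxyl, and give 12.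

3. Step 4. Acyl substitution at an ester carbonyl flanked by two ortho substituents and deactivated by the neighbouring phenoxide may be too slow, and forcing it may cause decarboxylation. The fallback sets out from 8 and comes back at 10, leaving out 9. Compound 8 is treated with a larger excess of BBr3 (6 equiv) in CH2Cl2 at 20 → 40 °C, then water. Both methyl–oxygen bonds, of the ether and of the ester, should be cleaved by bromide attack at the unhindered methyl carbons, a mode that the ortho substituents do not affect. No new compound arises on this path (F0).

**Further compounds**

F1 | step 3 | methyl 4,5-dimethoxy-3,7-dioxooctanoate | COC(=O)CC(=O)C(OC)C(OC)CC(C)=O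
F2 | step 6 | 4-methylbenzene-1,2-diol | Cc1ccc(O)c(O)c1
F0 | step 4 | none | none
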